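Ring C is cut from the target at the ester between rings B and C and is traced back to a non-aromatic cyclohexane-1,3-dione. The feature exploited is ring C's substitution. Oxygen on c2 and c4 is a masked 1,3-diketone, while c5 (oxygen) and c6 (methyl) can begin as sp3 carbons. In one flask the enolate of methyl benzyloxyacetate adds to tert-butyl 2-ethylidene-3-oxobutanoate, an alkene carrying acetyl and ester groups (bond c5–c6). The acetyl methyl then closes onto the methyl ester (bond c3–c4). All six carbons and every substituent are thereby placed unambiguously, and dehydrogenation gives the arene. Benzyl lecanorate from orsellinic acid supplies rings A and B.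

Key step: step 2

Remark: the target has no stereocentre, so 3 is used as an E/Z mixture and 6 and 7 as diastereomer mixtures. The ring C locants c1–c6 (c1 bears the carbonyl group) are kept in the names of 7–10.

Step 1
Reactants: 1 tert-butyl acetoacetate; 2 acetaldehyde
Product: 3 tert-butyl 2-ethylidene-3-oxobutanoate (E/Z mixture, drawn Z)
Conditions: 2 (3 equiv), piperidine (5 mol%), AcOH (5 mol%), 4 Å MS, CH2Cl2, −10 → 0 °C; used fresh
Reagents that add atoms: none
Why: Knoevenagel condensation, in which low temperature, excess aldehyde and short contact time hold back a second acetoacetate from adding to the reactive product.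

Step 2
Reactants: 4 methyl 2-(benzyloxy)acetate; 3 tert-butyl 2-ethylidene-3-oxobutanoate
Product: 7 tert-butyl 5-(benzyloxy)-6-methyl-2,4-dioxocyclohexane-1-carboxylate (diastereomer mixture), via lithium enolate 5 (not isolated), via open-chain Michael adduct 6 (not isolated)
Conditions: 4, LiN(iPr)2 (LDA, 1.05 equiv), THF, −78 °C; slow addition of 3, −78 → −20 °C; KOtBu (2 equiv), THF, −20 °C → rt; 1 M HCl to pH 3, 0 °C
Reagents that add atoms: none
Why: Enolate 5 attacks the β-carbon of 3 (Michael addition of an ester enolate to an alkylidene 1,3-dicarbonyl compound), forming c5–c6 and the stabilised enolate of 6; excess KOtBu then reversibly deprotonates the acetyl methyl group, whose carbanion attacks the methyl ester (intramolecular Claisen condensation of Dieckmann type), forming c3–c4 with loss of methoxide. The closest known reaction type is the alkoxide-mediated Michael–Claisen union of an acetoacetate and a crotonate to a dihydroresorcylate, from which this step differs only in which partner is the donor in the first bond. The single ring closes in a 6-(enolendo)-exo-trig mode, allowed for six-membered rings, whereas attack of the c1 or c5 carbanion on any carbonyl group would need a four-membered ring, and closure through the enolate oxygen gives an enol lactone that alkoxide reopens. c1, c5 and c6 form without any controlling element as a diastereomer mixture, which is acceptable because all three become sp2 in step 3. The step needs conjugate addition to beat attack at the ketone and proton abstraction from the γ-hydrogens of 3: two acceptor groups on one alkene carbon, −78 °C and slow addition of 3 to 5 secure this, and an aldolate formed at the ketone can revert on warming while the conjugate adduct is held as a stabilised enolate. The tert-butyl ester resists enolate and alkoxide so that only the methyl ester acylates, keeping c1 deprotonated blocks retro-Michael cleavage, and final deprotonation of the acidic dione makes the closure irreversible.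

Step 3
Reactants: 7 tert-butyl 5-(benzyloxy)-6-methyl-2,4-dioxocyclohexane-1-carboxylate
Product: 8 tert-butyl 5-(benzyloxy)-2,4-dihydroxy-6-methylbenzoate
Conditions: I2 (0.2 equiv), DMSO, 70 °C, N2
Reagents that add atoms: none
Why: Iodine-catalysed oxidative aromatisation of a cyclohexane-1,3-dione with DMSO as terminal oxidant (iodination at an enolic carbon, loss of HI toward c6, tautomerisation), and because HI is recycled to I2 and never accumulates, the tert-butyl ester and the c5 benzyl ether should survive.

Step 4
Reactants: 8 tert-butyl 5-(benzyloxy)-2,4-dihydroxy-6-methylbenzoate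
Product: 9 tert-butyl 2,4,5-tris(benzyloxy)-6-methylbenzoate
Conditions: BnBr (2.5 equiv), K2CO3 (3 equiv), DMF, 60 °C, N2
Reagents that add atoms: benzyl bromide, BrCc1ccccc1
Why: Williamson ether synthesis, in which warming in a polar aprotic solvent also alkylates the hydrogen-bonded c2 phenol and the tert-butyl ester is inert to carbonate.

Step 5
Reactants: 9 tert-butyl 2,4,5-tris(benzyloxy)-6-methylbenzoate
Product: 10 2,4,5-tris(benzyloxy)-6-methylbenzoic acid
Conditions: CF3CO2H/CH2Cl2 (1:4), 0 °C → rt, short contact
Reagents that add atoms: none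
Why: Acid-catalysed tert-butyl ester cleavage by alkyl–oxygen fission is indifferent to the two ortho substituents that would block saponification, and dilute acid for a short time spares the aryl benzyl ethers and avoids protodecarboxylation.

Step 6
Reactants: 11 orsellinic acid (2,4-dihydroxy-6-methylbenzoic acid)
Product: 12 benzyl 2,4-dihydroxy-6-methylbenzoate
Conditions: BnBr (1.05 equiv), KHCO3 (1.2 equiv), DMF, rt
Reagents that add atoms: benzyl bromide, BrCc1ccccc1
Why: Carboxylate O-alkylation (SN2), selective because hydrogencarbonate ionises only the carboxylic acid and leaves both phenols protonated.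

Step 7
Reactants: 11 orsellinic acid
Product: 14 4-[(tert-butyldimethylsilyl)oxy]-2-hydroxy-6-methylbenzoic acid, via bis-silylated ester 13 (not isolated)
Conditions: TBSCl (2.3 equiv), imidazole (5 equiv), DMF, 0 °C → rt; crude in AcOH/THF/H2O (3:1:1), rt
Reagents that add atoms: tert-butyldimethylsilyl chloride, CC(C)(C)[Si](C)(C)Cl
Why: Silyl protection followed by selective solvolysis, since silylation takes the carboxyl group and the unchelated 4-OH while the hydrogen-bonded 2-OH lags, and dilute acetic acid then hydrolyses only the labile silyl ester.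

Step 8
Reactants: 14 4-[(tert-butyldimethylsilyl)oxy]-2-hydroxy-6-methylbenzoic acid; 12 benzyl 2,4-dihydroxy-6-methylbenzoate
Product: 15 benzyl 4-({4-[(tert-butyldimethylsilyl)oxy]-2-hydroxy-6-methylbenzoyl}oxy)-2-hydroxy-6-methylbenzoate
Conditions: DCC (1.1 equiv), DMAP (5 mol%), toluene/CH2Cl2, 0 °C → rt
Reagents that add atoms: none
Why: Steglich esterification, regioselective because the 4-OH of 12 is the only phenol in either partner not tied up in a hydrogen bond to a neighbouring carbonyl group.

Step 9
Reactants: 15 silyl-protected A–B depside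
Product: 16 benzyl 4-[(2,4-dihydroxy-6-methylbenzoyl)oxy]-2-hydroxy-6-methylbenzoate (benzyl lecanorate)
Conditions: Bu4NF (1.1 equiv), AcOH (1.2 equiv), THF, 0 °C
Reagents that add atoms: none
Why: Fluoride-induced cleavage of a phenolic silyl ether, in which the acetic acid buffer protonates the phenoxide as it forms so that neither the depside link nor the benzyl ester is attacked.

Step 10
Reactants: 10 2,4,5-tris(benzyloxy)-6-methylbenzoic acid; 16 benzyl lecanorate
Product: 18 benzyl 2-hydroxy-4-[(2-hydroxy-6-methyl-4-{[2,4,5-tris(benzyloxy)-6-methylbenzoyl]oxy}benzoyl)oxy]-6-methylbenzoate, via mixed trifluoroacetic anhydride 17 (not isolated)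
Conditions: 10, (CF3CO)2O (3 equiv), toluene, 0 °C; then 16, rt
Reagents that add atoms: none
Why: Mixed-anhydride esterification as commonly used for depsides, in which the electron-rich hindered acid acylates through the acylium-like anhydride 17 and only the ring B 4-OH of 16 lacks the hydrogen bond that disables the two ortho hydroxyls.

Step 11
Reactants: 18 fully protected tridepside
Product: 19 CNP0248995.0, 2-hydroxy-4-[(2-hydroxy-6-methyl-4-{[2,4,5-trihydroxy-6-methylbenzoyl]oxy}benzoyl)oxy]-6-methylbenzoic acid
Conditions: H2 (1 atm), Pd/C (10 wt%), THF/EtOAc, rt; filtration under N2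
Reagents that add atoms: none
Why: Catalytic hydrogenolysis removes the three benzyl ethers and the benzyl ester under neutral conditions that leave both aryl ester links untouched, while a non-nucleophilic solvent and exclusion of air protect the oxidation-prone trioxygenated ring C.

Compound list
1 | tert-butyl acetoacetate | CC(=O)CC(=O)OC(C)(C)C | starting material
2 | acetaldehyde | CC=O | starting material
3 | tert-butyl 2-ethylidene-3-oxobutanoate (E/Z mixture, drawn Z) | C/C=C(/C(C)=O)C(=O)OC(C)(C)C | intermediate
4 | methyl 2-(benzyloxy)acetate | COC(=O)COCc1ccccc1 | starting material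
5 | lithium 2-(benzyloxy)-1-methoxyethen-1-olate (chelated enolate of 4, OLi cis to OBn) | [Li+].CO/C([O-])=C/OCc1ccccc1 | intermediate
6 | 1-tert-butyl 5-methyl 2-acetyl-4-(benzyloxy)-3-methylpentanedioate (present as its enolate, drawn neutral; diastereomer mixture) | COC(=O)C(OCc1ccccc1)C(C)C(C(C)=O)C(=O)OC(C)(C)C | intermediate
7 | tert-butyl 5-(benzyloxy)-6-methyl-2,4-dioxocyclohexane-1-carboxylate (diastereomer mixture) | CC1C(OCc2ccccc2)C(=O)CC(=O)C1C(=O)OC(C)(C)C | intermediate
8 | tert-butyl 5-(benzyloxy)-2,4-dihydroxy-6-methylbenzoate | Cc1c(OCc2ccccc2)c(O)cc(O)c1C(=O)OC(C)(C)C | intermediate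
9 | tert-butyl 2,4,5-tris(benzyloxy)-6-methylbenzoate | Cc1c(OCc2ccccc2)c(OCc2ccccc2)cc(OCc2ccccc2)c1C(=O)OC(C)(C)C | intermediate
10 | 2,4,5-tris(benzyloxy)-6-methylbenzoic acid | Cc1c(OCc2ccccc2)c(OCc2ccccc2)cc(OCc2ccccc2)c1C(=O)O | intermediate
11 | orsellinic acid (2,4-dihydroxy-6-methylbenzoic acid) | Cc1cc(O)cc(O)c1C(=O)O | starting material
12 | benzyl 2,4-dihydroxy-6-methylbenzoate | Cc1cc(O)cc(O)c1C(=O)OCc1ccccc1 | intermediate
13 | tert-butyldimethylsilyl 4-[(tert-butyldimethylsilyl)oxy]-2-hydroxy-6-methylbenzoate | Cc1cc(O[Si](C)(C)C(C)(C)C)cc(O)c1C(=O)O[Si](C)(C)C(C)(C)C | intermediate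
14 | 4-[(tert-butyldimethylsilyl)oxy]-2-hydroxy-6-methylbenzoic acid | Cc1cc(O[Si](C)(C)C(C)(C)C)cc(O)c1C(=O)O | intermediate
15 | benzyl 4-({4-[(tert-butyldimethylsilyl)oxy]-2-hydroxy-6-methylbenzoyl}oxy)-2-hydroxy-6-methylbenzoate | Cc1cc(OC(=O)c2c(C)cc(O[Si](C)(C)C(C)(C)C)cc2O)cc(O)c1C(=O)OCc1ccccc1 | intermediate
16 | benzyl 4-[(2,4-dihydroxy-6-methylbenzoyl)oxy]-2-hydroxy-6-methylbenzoate (benzyl lecanorate) | Cc1cc(OC(=O)c2c(C)cc(O)cc2O)cc(O)c1C(=O)OCc1ccccc1 | intermediate
17 | 2,4,5-tris(benzyloxy)-6-methylbenzoic trifluoroacetic anhydride | Cc1c(OCc2ccccc2)c(OCc2ccccc2)cc(OCc2ccccc2)c1C(=O)OC(=O)C(F)(F)F | intermediate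
18 | benzyl 2-hydroxy-4-[(2-hydroxy-6-methyl-4-{[2,4,5-tris(benzyloxy)-6-methylbenzoyl]oxy}benzoyl)oxy]-6-methylbenzoate | Cc1cc(OC(=O)c2c(C)cc(OC(=O)c3c(OCc4ccccc4)cc(OCc4ccccc4)c(OCc4ccccc4)c3C)cc2O)cc(O)c1C(=O)OCc1ccccc1 | intermediate
19 | CNP0248995.0 | Cc1cc(OC(=O)c2c(C)cc(OC(=O)c3c(O)cc(O)c(O)c3C)cc2O)cc(O)c1C(=O)O | target

Total step count: 11. Longest linear sequence: 7 steps (1, 2, 3, 4, 5, 10, 11).

Steps most likely to fail

Step 2. Several things may go wrong:
- The basic enolate may take a γ-proton from 3 instead of adding, after which the acceptor oligomerises.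
- Attack at the ketone may persist.
- The adduct may fragment during the closure.

The fallback separates the two bonds and removes the strong base from the first. Setting out from 4, deprotonation with LiN(iPr)2 and trapping with Me3SiCl gives the ketene silyl acetal (Z)-{[2-(benzyloxy)-1-methoxyethenyl]oxy}trimethylsilane F1. F1 adds to 3 in a Mukaiyama–Michael reaction (Sc(OTf)3 catalyst, CH2Cl2, −78 °C). Aqueous work-up delivers 6, which is now isolated and purified. A separate closure with KOtBu in THF comes back to the route at 7.

Step 3. Several processes may compete with the oxidation: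
- Acid-promoted loss of benzyl alcohol across c5–c6 would aromatise the ring without oxidation and lose the c5 oxygen.
- Loss of the tert-butyl group followed by decarboxylation.
- Ring iodination or over-oxidation of the electron-rich phenol.

The fallback dehydrogenates a masked dienol under non-acidic conditions. Setting out from 7, KN(SiMe3)2 (2.2 equiv) and TBSCl give tert-butyl 5-(benzyloxy)-2,4-bis[(tert-butyldimethylsilyl)oxy]-6-methylcyclohexa-1,3-diene-1-carboxylate F2. DDQ in toluene over solid NaHCO3 aromatises this cyclohexadiene to tert-butyl 5-(benzyloxy)-2,4-bis[(tert-butyldimethylsilyl)oxy]-6-methylbenzoate F3, whose masked phenols cannot be oxidised further. Bu4NF/AcOH then comes back to the route at 8.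

Step 10. Three processes may intervene:
- Acyl transfer from the doubly ortho-substituted acid may be slow.
- The existing A–B ester link may scramble in the acidic medium.
- The chelated hydroxyls may be acylated.

The fallback builds the chain from the other end, so that no depside bond is present in the acidic coupling. Setting out from 11, allyl bromide and KHCO3 in DMF give allyl 2,4-dihydroxy-6-methylbenzoate F4. Acid 10, activated as 17, acylates the 4-OH of F4 to give allyl 2-hydroxy-6-methyl-4-{[2,4,5-tris(benzyloxy)-6-methylbenzoyl]oxy}benzoate F5. Tsuji–Trost deallylation with the zerovalent palladium complex Pd(PPh3)4 and N-methylaniline gives 2-hydroxy-6-methyl-4-{[2,4,5-tris(benzyloxy)-6-methylbenzoyl]oxy}benzoic acid F6. A neutral DCC coupling of F6 with 12 comes back to the route at 18.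

Further compounds
F1 | step 2 | (Z)-{[2-(benzyloxy)-1-methoxyethenyl]oxy}trimethylsilane | CO/C(O[Si](C)(C)C)=C/OCc1ccccc1
F2 | step 3 | tert-butyl 5-(benzyloxy)-2,4-bis[(tert-butyldimethylsilyl)oxy]-6-methylcyclohexa-1,3-diene-1-carboxylate (diastereomer mixture) | CC1C(OCc2ccccc2)C(O[Si](C)(C)C(C)(C)C)=CC(O[Si](C)(C)C(C)(C)C)=C1C(=O)OC(C)(C)C
F3 | step 3 | tert-butyl 5-(benzyloxy)-2,4-bis[(tert-butyldimethylsilyl)oxy]-6-methylbenzoate | Cc1c(OCc2ccccc2)c(O[Si](C)(C)C(C)(C)C)cc(O[Si](C)(C)C(C)(C)C)c1C(=O)OC(C)(C)C
F4 | step 10 | allyl 2,4-dihydroxy-6-methylbenzoate | C=CCOC(=O)c1c(C)cc(O)cc1O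
F5 | step 10 | allyl 2-hydroxy-6-methyl-4-{[2,4,5-tris(benzyloxy)-6-methylbenzoyl]oxy}benzoate | C=CCOC(=O)c1c(C)cc(OC(=O)c2c(OCc3ccccc3)cc(OCc3ccccc3)c(OCc3ccccc3)c2C)cc1O
F6 | step 10 | 2-hydroxy-6-methyl-4-{[2,4,5-tris(benzyloxy)-6-methylbenzoyl]oxy}benzoic acid | OC(=O)c1c(C)cc(OC(=O)c2c(OCc3ccccc3)cc(OCc3ccccc3)c(OCc3ccccc3)c2C)cc1O
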